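## The problem

1. The target 14 is 5,2',5'-trihydroxy-6,7,8,4'-tetramethoxyflavone. Benzene ring A is fused through C4a–C8a to 4-pyranone ring C, which carries the 2,5-dihydroxy-4-methoxyphenyl ring B at C2.
2. There is no stereocentre and no hindered axis. The whole problem is positional: nine oxygen atoms, four of them methylated and three free as hydroxyl groups, on a C15 skeleton.
3. Ring A is hexasubstituted. C5, C6, C7, C8 and C8a all bear oxygen, C4a bears the carbonyl carbon C4, and of the four exocyclic oxygens only the one at C5 is free. An aromatic precursor would therefore have to be oxygenated one position at a time and then demethylated selectively.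
4. Ring B is a methoxyhydroquinone, with its hydroxyl groups at C2' and C5' para to each other. These two must be kept distinct from 4'-OMe, and the ring is easily oxidised to the quinone.
5. Ring A is itself a 4-methoxyphenol, with 5-OH para to 8-OMe. Late one-electron oxidants are excluded, and so is an excess of hard Lewis acid, which attacks 6-OMe once the 5-OH/C4=O chelate exists.
6. The feature that opens the plan is the chain C5(OH)–C6(OMe)–C7(OMe)–C8(OMe). It consists of four contiguous oxygen-bearing carbons whose ends are para to each other. The two remaining ring A atoms, C4a and C8a, are at the same time a C=C bond of ring C, namely C5=C6 of a monocyclic 4-pyranone.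
7. This is the signature of the hydroquinone monoether formed by electrocyclic ring expansion of a 4-alkenyl-4-methoxycyclobutenone made from dimethyl squarate 7. The four carbons and their four oxygens come from 7, and the ketene carbon ends as the single free phenol at C5, peri to C4=O.

## Retrosynthesis

**14 ⇒ 13 (the two O–CH2Ph bonds at O2' and O5').**
- The ring B hydroquinone must pass a strong base, a hard methylating agent and about 140 °C, so it is carried masked.
- Methyl ethers could not be told from 4'-OMe. Unmasking a trimethoxy ring B through its quinone would strike the 5-OH/8-OMe pair of ring A first.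
- Acetal groups would draw metalation into ring B.
- Benzyl ethers avoid these faults and fall in a neutral hydrogenolysis. That reaction only has to spare C2=C3.

**13 ⇒ 10 (C4a–C5 cut and C5–C8 rejoined, so ring A is folded back into a four-membered ring).**
- Ring A is traced back through cyclohexadienone 12 and dienylketene 11 to cyclobutenone 10.
- Two other atom maps of a squarate onto ring A were weighed:
  - The map C6–C7–C8–C8a needs an acyclic α-alkoxy-β-acylvinyl anion and an extra protecting group at O5.
  - The map C8–C8a–C4a–C5 needs a pyranone-fused cyclobutenedione, a dimethoxyvinyl anion and a regioselective addition.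
- The chosen map C5–C8 uses the symmetric compound 7 unchanged.
- Compound 10 contains no ring A at all. All the substituent relations of ring A are reduced to one C–C bond between two small pieces.
- The forward step must open the ring with the pyranone turned inward and must close onto pyranone C5.

**10 ⇒ 6 + 7 (C8–C8a and the O–CH3 bond at O8).**
- The carbinol carbon of a squarate adduct ends next to the point of attachment.
- Attachment through C6 of pyranone 6 (the future C8a) puts the carbinol oxygen at C8, where it is to be methylated, and the ketene oxygen at C5, where it is to stay free.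
- Attachment through C5 would invert this pattern. It would also need an anion that has the ring oxygen as a β-leaving group.
- The two carbonyl groups of 7 are equivalent, so the addition of 8 raises no regiochemical question. The alkoxide 9 is methylated in the same flask.
- The forward reaction requires selective deprotonation of C6–H of 6.

**6 ⇒ 3 + 4 (flavone bonds C3–C4 and O1–C8a).**
- The pyranone is cut into methyl ketone 3 and the three-carbon acid chloride 4, by way of enedione 5.
- The mirror-image cut, an aroyl chloride plus a C4 enone enolate, would need the ring B carboxylic acid and hence two more steps.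
- A hetero-Diels–Alder route would need the aldehyde and a later dehydrogenation.
- The forward reaction requires C-acylation of an enolate followed by an acid-catalysed addition–elimination.

**3 ⇒ 2 ⇒ 1 (C1'–C2 and the benzyl groups).**
- In methoxyhydroquinone 1 the only open position activated by two oxygen donors is para to OMe and ortho to OH. That position is the future C1'.
- One acylation therefore sets the complete ring B pattern in 2. Benzylation then gives 3.

## Roads not taken

**Alternative 1:** the obvious road, cutting O1–C2 and C2–C3.
- Forward: 2'-hydroxy-3',4',5',6'-tetramethoxyacetophenone A1 is O-aroylated and rearranged (Baker–Venkataraman) to the 1,3-diketone A2. Cyclodehydration, Lewis-acid cleavage of 5-OMe and debenzylation follow.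
- All the difficulty of ring A is merely moved into A1. That compound has to be built from a trioxygenated phenol by acylation, persulfate hydroxylation and methylation, one oxygen at a time.
- The 5-OH must then be re-exposed in the presence of six other aryl ethers, two of them benzyl.
- The chosen plan takes the four oxygenated carbons from one purchased C4 unit and never has to differentiate O5.

**Alternative 2:** cut C2–C1'.
- Ring B is the reduced form of 2-methoxy-1,4-benzoquinone A4.
- The forward key step would be a dehydrogenative coupling of C2–H of 5-hydroxy-6,7,8-trimethoxychromone A3 with C5–H of A4 under catalysis by divalent palladium. This would give flavone-quinone A5, and mild reduction would follow.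
- The quinone site is well explained. The methoxy group turns C4=O of A4 into a vinylogous ester, so attack goes to C5.
- The chromone site is not. Electrophilic palladation of chromones takes place at C3, the β-carbon of the enol ether, which leads into the isoflavone series.
- The terminal oxidant would also attack the 4-methoxyphenol of ring A.
- Compound A3 still contains the whole ring A problem.

**Alternative 3:** the same squarate 7 with a different atom map, in which its carbons become C6–C7–C8–C8a.
- A lithiated alkoxyallene supplies C5, C4a and C4.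
- Thermolysis of the O-methylated adduct gives o-quinone methide A6. An inverse-demand hetero-Diels–Alder reaction with styrene A7 then closes ring C to flavan A8, so rings A and C form in one operation.
- The product is at the wrong oxidation level. C4H2 must become C=O and C2–C3 must be dehydrogenated, both next to a pentaalkoxybenzene and two benzyl ethers.
- The 5-OMe must then be cleaved after all, and a stereocentre at C2 is made only to be destroyed.
- This costs four or five steps after the key step. The chosen plan needs one.

Key step: step 5

Remark on the chemistry: the target is achiral. Compounds 9, 10 and 12 each have one stereocentre, form as racemates and lose it in step 5. Only the double bonds of 4, 5 and 11 carry a configuration in their SMILES.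

## Steps

Step 1
Reactants: 1 2-methoxybenzene-1,4-diol (methoxyhydroquinone)
Product: 2 1-(2,5-dihydroxy-4-methoxyphenyl)ethan-1-one
Conditions: AcOH (1.2 equiv), BF3·OEt2 (solvent), 90 °C; H2O work-up
Reagents that add atoms: acetic acid CC(=O)O
Why: Friedel–Crafts (Nencki-type) C-acylation of a phenol; C5 of 1 is para to OMe and ortho to OH, the only unhindered site activated by two donors. The chelated, deactivated o-hydroxyketone should not acylate a second time.

Step 2
Reactants: 2 1-(2,5-dihydroxy-4-methoxyphenyl)ethan-1-one
Product: 3 1-[2,5-bis(benzyloxy)-4-methoxyphenyl]ethan-1-one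
Conditions: BnBr (2.5 equiv), K2CO3, DMF, 70 °C
Reagents that add atoms: benzyl bromide BrCc1ccccc1
Why: Williamson ether synthesis; warm DMF is chosen so that the hydrogen-bonded 2-OH is alkylated as well as the free 5-OH.

Step 3
Reactants: 3 1-[2,5-bis(benzyloxy)-4-methoxyphenyl]ethan-1-one; 4 (E)-3-ethoxyprop-2-enoyl chloride
Product: 6 2-[2,5-bis(benzyloxy)-4-methoxyphenyl]-4H-pyran-4-one, via ethoxyenedione 5 (not isolated)
Conditions: LiN(SiMe3)2 (2.2 equiv), THF, −78 °C; 4, −78 → 0 °C; then TFA (excess), CH2Cl2, rt
Reagents that add atoms: none
Why: Claisen-type C-acylation of a lithium enolate by an acid chloride, with the second equivalent of base taking up the acidic diketone 5. Acid then triggers 6-endo addition of the aryl ketone enol oxygen to the β-ethoxyenone and loss of EtOH, the established γ-pyrone synthesis through 5-alkoxypent-4-ene-1,3-diones.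

Step 4
Reactants: 6 2-[2,5-bis(benzyloxy)-4-methoxyphenyl]-4H-pyran-4-one; 7 3,4-dimethoxycyclobut-3-ene-1,2-dione (dimethyl squarate)
Product: 10 (±)-4-{6-[2,5-bis(benzyloxy)-4-methoxyphenyl]-4-oxo-4H-pyran-2-yl}-2,3,4-trimethoxycyclobut-2-en-1-one, via 6-lithiopyranone 8 (not isolated), via lithium alkoxide 9 (not isolated)
Conditions: lithium 2,2,6,6-tetramethylpiperidide (1.1 equiv, from the amine and n-BuLi), THF, −78 °C, 6 added to the base; 7 (1.2 equiv), −78 °C; MeOTf (1.1 equiv), −78 → −20 °C
Reagents that add atoms: methyl trifluoromethanesulfonate COS(=O)(=O)C(F)(F)F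
Why: Proposed new method: C6–H of 6 lies next to the ring oxygen of a 4-pyranone, whose 4-oxidopyrylium resonance form makes it the most acidic C–H (an in-plane, ylide-like carbanion with no β-leaving group), so the hindered, non-nucleophilic amide should give 8; the closest known reaction types are the C2 lithiation of 1-alkyl-4-pyridones and 4-quinolones and the C2 metalation of chromones by tetramethylpiperidide bases. 1,2-Addition of an organolithium to one of the two equivalent carbonyl groups of 7 and capture of the alkoxide by MeOTf are standard squarate chemistry, and 9 is far more nucleophilic than the pyranone carbonyl oxygen, so one equivalent of MeOTf should suffice. The quaternary centre of 10 forms as a racemate and is erased in step 5.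

Step 5
Reactants: 10 (±)-4-{6-[2,5-bis(benzyloxy)-4-methoxyphenyl]-4-oxo-4H-pyran-2-yl}-2,3,4-trimethoxycyclobut-2-en-1-one
Product: 13 2-[2,5-bis(benzyloxy)-4-methoxyphenyl]-5-hydroxy-6,7,8-trimethoxy-4H-chromen-4-one, via dienylketene 11 (not isolated), via cyclohexadienone 12 (not isolated)
Conditions: degassed p-xylene (0.01 M), 138 °C, Ar
Reagents that add atoms: none
Why: Thermal cyclobutenone-to-phenol ring expansion of a squarate adduct (Moore rearrangement), a reaction type with close precedent for aryl, furyl, thienyl, pyridyl and dihydropyranyl groups at C4. Heating breaks the C1–C4 bond of 10 in a conrotatory 4π electrocyclic opening, and torquoselectivity sends the donor OMe at C4 outward and the π-acceptor pyranonyl group inward, so only the (Z)-dienylketene 11 with the pyranone next to the ketene should form. Ring A is then closed by a disrotatory 6π electrocyclisation of the triene made of the ketene C=C, the central C=C and pyranone C5=C6, which forms the C4a–C5 bond with matched polarity, since the ketene carbon is electrophilic and pyranone C5, the β-carbon of the O1–C6=C5 enol ether, is the nucleophilic site of the heterocycle. Dienone 12 holds its only sp3 hydrogen at C4a between two carbonyl groups and should enolise at once, gaining the aromaticity of ring A, the pyranone conjugation and the 5-OH···O=C4 hydrogen bond, which makes the sequence irreversible. No stereocentre remains, because that of 10 is lost in the opening and that of 12 in the enolisation. Regioselectivity is fixed by the substrate, because the pyranone carbon that bears the four-membered ring has a single carbon neighbour (C5, the other being O1), and the oxygen pattern is fixed by the atom map: carbinol carbon to C8 (OMe), the two vinyl carbons of 7 to C7 and C6 (OMe), ketene carbon to C5 (free OH). High dilution and exclusion of air are needed so that the ketene is not intercepted by the product phenol and the 4-methoxyphenol of 13 is not oxidised.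

Step 6
Reactants: 13 2-[2,5-bis(benzyloxy)-4-methoxyphenyl]-5-hydroxy-6,7,8-trimethoxy-4H-chromen-4-one
Product: 14 2-(2,5-dihydroxy-4-methoxyphenyl)-5-hydroxy-6,7,8-trimethoxy-4H-chromen-4-one (target)
Conditions: H2 (1 atm), Pd/C (10 wt %), EtOAc–MeOH, rt; filtration under Ar
Reagents that add atoms: none
Why: Hydrogenolysis of aryl benzyl ethers, the usual last step for benzyl-protected hydroxyflavones. Methyl ethers, the chelated 5-OH and the conjugated C2=C3 bond should be untouched at one atmosphere.

## Compound list

1 | 2-methoxybenzene-1,4-diol | COc1cc(O)ccc1O | starting material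
2 | 1-(2,5-dihydroxy-4-methoxyphenyl)ethan-1-one | COc1cc(O)c(C(C)=O)cc1O | intermediate
3 | 1-[2,5-bis(benzyloxy)-4-methoxyphenyl]ethan-1-one | COc1cc(OCc2ccccc2)c(C(C)=O)cc1OCc1ccccc1 | intermediate
4 | (E)-3-ethoxyprop-2-enoyl chloride | CCO/C=C/C(Cl)=O | starting material
5 | (E)-1-[2,5-bis(benzyloxy)-4-methoxyphenyl]-5-ethoxypent-4-ene-1,3-dione | CCO/C=C/C(=O)CC(=O)c1cc(OCc2ccccc2)c(OC)cc1OCc1ccccc1 | intermediate
6 | 2-[2,5-bis(benzyloxy)-4-methoxyphenyl]-4H-pyran-4-one | COc1cc(OCc2ccccc2)c(-c2cc(=O)cco2)cc1OCc1ccccc1 | intermediate
7 | 3,4-dimethoxycyclobut-3-ene-1,2-dione (dimethyl squarate) | COC1=C(OC)C(=O)C1=O | starting material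
8 | {6-[2,5-bis(benzyloxy)-4-methoxyphenyl]-4-oxo-4H-pyran-2-yl}lithium | [Li]c1cc(=O)cc(-c2cc(OCc3ccccc3)c(OC)cc2OCc2ccccc2)o1 | intermediate
9 | lithium (±)-1-{6-[2,5-bis(benzyloxy)-4-methoxyphenyl]-4-oxo-4H-pyran-2-yl}-2,3-dimethoxy-4-oxocyclobut-2-en-1-olate | [Li]OC1(c2cc(=O)cc(-c3cc(OCc4ccccc4)c(OC)cc3OCc3ccccc3)o2)C(OC)=C(OC)C1=O | intermediate
10 | (±)-4-{6-[2,5-bis(benzyloxy)-4-methoxyphenyl]-4-oxo-4H-pyran-2-yl}-2,3,4-trimethoxycyclobut-2-en-1-one | COC1=C(OC)C(OC)(c2cc(=O)cc(-c3cc(OCc4ccccc4)c(OC)cc3OCc3ccccc3)o2)C1=O | intermediate
11 | (Z)-4-{6-[2,5-bis(benzyloxy)-4-methoxyphenyl]-4-oxo-4H-pyran-2-yl}-2,3,4-trimethoxybuta-1,3-dien-1-one | O=C=C(OC)/C(OC)=C(/OC)c1cc(=O)cc(-c2cc(OCc3ccccc3)c(OC)cc2OCc2ccccc2)o1 | intermediate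
12 | (±)-2-[2,5-bis(benzyloxy)-4-methoxyphenyl]-6,7,8-trimethoxy-4aH-chromene-4,5-dione | COC1=C(OC)C(=O)C2C(=O)C=C(c3cc(OCc4ccccc4)c(OC)cc3OCc3ccccc3)OC2=C1OC | intermediate
13 | 2-[2,5-bis(benzyloxy)-4-methoxyphenyl]-5-hydroxy-6,7,8-trimethoxy-4H-chromen-4-one | COc1cc(OCc2ccccc2)c(-c2cc(=O)c3c(O)c(OC)c(OC)c(OC)c3o2)cc1OCc1ccccc1 | intermediate
14 | 2-(2,5-dihydroxy-4-methoxyphenyl)-5-hydroxy-6,7,8-trimethoxy-4H-chromen-4-one | COc1cc(O)c(-c2cc(=O)c3c(O)c(OC)c(OC)c(OC)c3o2)cc1O | target

## Step count and least certain steps

Total steps: 6. Longest linear sequence: 6 (1 → 2 → 3 → 6 → 10 → 13 → 14). Compounds 4 and 7 are bought.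

**Step 4 (the labelled step).**
- What may go wrong:
  - The carbonyl oxygen may direct deprotonation to C3 or C5. The ring oxygen would then be lost by β-elimination, opening the ring to an ynone enolate.
  - The lithiated pyranone may add to pyranone that has not yet been deprotonated.
  - The pyranone carbonyl oxygen may be methylated if MeOTf is in excess.
- Fallback (known chemistry): the C8–C8a bond is made with a lithium acetylide, the best-precedented class of nucleophile for squarates, and ring C is closed afterwards. The fallback sets out from 3 and 7 and comes back at 10.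
  - The lithium enolate of 3 is C-acylated with 3-(trimethylsilyl)propynoyl chloride to 1-[2,5-bis(benzyloxy)-4-methoxyphenyl]-5-(trimethylsilyl)pent-4-yne-1,3-dione F1.
  - F1 is converted with LiN(SiMe3)2 into its enolate, which masks both carbonyl groups. It is then desilylated in the flask with MeLi·LiBr to the acetylide and added to 7.
  - After an acidic quench this should give 4-{5-[2,5-bis(benzyloxy)-4-methoxyphenyl]-3,5-dioxopent-1-yn-1-yl}-4-hydroxy-2,3-dimethoxycyclobut-2-en-1-one F2.
  - The 6-endo-dig oxa-Michael addition of the diketone enol to the ynone uses catalytic TFA or Et3N at room temperature, far below the temperature at which alkynylcyclobutenones rearrange. It closes the pyranone to 4-{6-[2,5-bis(benzyloxy)-4-methoxyphenyl]-4-oxo-4H-pyran-2-yl}-4-hydroxy-2,3-dimethoxycyclobut-2-en-1-one F3.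
  - MeI and Ag2O methylate the tertiary alcohol of F3 to give 10.

**Step 5 (key step).**
- What may go wrong:
  - The 6π closure costs the cyclic conjugation of the pyranone and may be slow.
  - The reversibly formed ketene would then be consumed by dimerisation or by addition of the product phenol.
  - Traces of air would oxidise the electron-rich product.
- Fallback: ring A is taken from an aromatic precursor. The fallback sets out from 3 and comes back at 13.
  - Haloform oxidation of 3 (NaOCl, aqueous dioxane) gives 2,5-bis(benzyloxy)-4-methoxybenzoic acid F4.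
  - (COCl)2 with catalytic DMF gives 2,5-bis(benzyloxy)-4-methoxybenzoyl chloride F5.
  - A1 is bought from a specialist supplier or made as outlined under Alternative 1. It is demethylated next to the carbonyl group with BCl3 to the mirror-symmetric 1-(2,6-dihydroxy-3,4,5-trimethoxyphenyl)ethan-1-one F6.
  - The polyanion of F6, made with excess LiN(SiMe3)2, is C-acylated by F5. This gives 1-[2,5-bis(benzyloxy)-4-methoxyphenyl]-3-(2,6-dihydroxy-3,4,5-trimethoxyphenyl)propane-1,3-dione F7.
  - Catalytic TsOH in hot toluene closes ring C to 13.
  - The two hydroxyl groups of F6 are equivalent, so either closure gives the same flavone and no late 5-O-demethylation is needed.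

**Step 3.**
- What may go wrong:
  - The enolate may be O-acylated or acylated twice.
  - The enolate may attack the β-carbon of 4 with loss of ethoxide, which leads toward the 2-pyranone series.
  - The acid chloride may oligomerise.
- Fallback: it sets out from 3 and comes back at 6.
  - Claisen condensation of 3 with EtOAc (NaH) gives 1-[2,5-bis(benzyloxy)-4-methoxyphenyl]butane-1,3-dione F8.
  - The dianion of F8 (LiN(iPr)2, 2.2 equiv) is formylated at the terminal carbon by ethyl formate to 5-[2,5-bis(benzyloxy)-4-methoxyphenyl]-3,5-dioxopentanal F9.
  - F9 cyclodehydrates with acid to 6.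

**Step 6.**
- What may go wrong:
  - C2=C3 may be saturated while the hindered 2'-benzyl ether is cleaved slowly.
  - The ring B hydroquinone may be oxidised by air on the catalyst during filtration.
- Fallback: the cleavage is changed from reduction to ionisation. It sets out from 13 and comes back at 14. BCl3 with pentamethylbenzene as cation scavenger (CH2Cl2, −78 °C) removes both benzyl groups without a reductant or a metal surface. The low temperature protects 6-OMe. No new compound lies on the way.

## Further compounds

F1 | step 4 | 1-[2,5-bis(benzyloxy)-4-methoxyphenyl]-5-(trimethylsilyl)pent-4-yne-1,3-dione | COc1cc(OCc2ccccc2)c(C(=O)CC(=O)C#C[Si](C)(C)C)cc1OCc1ccccc1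
F2 | step 4 | (±)-4-{5-[2,5-bis(benzyloxy)-4-methoxyphenyl]-3,5-dioxopent-1-yn-1-yl}-4-hydroxy-2,3-dimethoxycyclobut-2-en-1-one | COC1=C(OC)C(O)(C#CC(=O)CC(=O)c2cc(OCc3ccccc3)c(OC)cc2OCc2ccccc2)C1=O
F3 | step 4 | (±)-4-{6-[2,5-bis(benzyloxy)-4-methoxyphenyl]-4-oxo-4H-pyran-2-yl}-4-hydroxy-2,3-dimethoxycyclobut-2-en-1-one | COC1=C(OC)C(O)(c2cc(=O)cc(-c3cc(OCc4ccccc4)c(OC)cc3OCc3ccccc3)o2)C1=O
F4 | step 5 | 2,5-bis(benzyloxy)-4-methoxybenzoic acid | COc1cc(OCc2ccccc2)c(C(=O)O)cc1OCc1ccccc1
F5 | step 5 | 2,5-bis(benzyloxy)-4-methoxybenzoyl chloride | COc1cc(OCc2ccccc2)c(C(=O)Cl)cc1OCc1ccccc1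
F6 | step 5 | 1-(2,6-dihydroxy-3,4,5-trimethoxyphenyl)ethan-1-one | COc1c(O)c(C(C)=O)c(O)c(OC)c1OC
F7 | step 5 | 1-[2,5-bis(benzyloxy)-4-methoxyphenyl]-3-(2,6-dihydroxy-3,4,5-trimethoxyphenyl)propane-1,3-dione | COc1cc(OCc2ccccc2)c(C(=O)CC(=O)c2c(O)c(OC)c(OC)c(OC)c2O)cc1OCc1ccccc1
F8 | step 3 | 1-[2,5-bis(benzyloxy)-4-methoxyphenyl]butane-1,3-dione | COc1cc(OCc2ccccc2)c(C(=O)CC(C)=O)cc1OCc1ccccc1
F9 | step 3 | 5-[2,5-bis(benzyloxy)-4-methoxyphenyl]-3,5-dioxopentanal | COc1cc(OCc2ccccc2)c(C(=O)CC(=O)CC=O)cc1OCc1ccccc1
F0 | step 6 | none | none
A1 | alternative 1 | 1-(2-hydroxy-3,4,5,6-tetramethoxyphenyl)ethan-1-one | COc1c(O)c(C(C)=O)c(OC)c(OC)c1OC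
A2 | alternative 1 | 1-[2,5-bis(benzyloxy)-4-methoxyphenyl]-3-(2-hydroxy-3,4,5,6-tetramethoxyphenyl)propane-1,3-dione | COc1cc(OCc2ccccc2)c(C(=O)CC(=O)c2c(O)c(OC)c(OC)c(OC)c2OC)cc1OCc1ccccc1
A3 | alternative 2 | 5-hydroxy-6,7,8-trimethoxy-4H-chromen-4-one | COc1c(OC)c(O)c2c(=O)ccoc2c1OC
A4 | alternative 2 | 2-methoxycyclohexa-2,5-diene-1,4-dione | COC1=CC(=O)C=CC1=O
A5 | alternative 2 | 2-(5-hydroxy-6,7,8-trimethoxy-4-oxo-4H-chromen-2-yl)-5-methoxycyclohexa-2,5-diene-1,4-dione | COC1=CC(=O)C(c2cc(=O)c3c(O)c(OC)c(OC)c(OC)c3o2)=CC1=O
A6 | alternative 3 | 2,3,4,5-tetramethoxy-6-methylidenecyclohexa-2,4-dien-1-one | C=C1C(=O)C(OC)=C(OC)C(OC)=C1OC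
A7 | alternative 3 | 1,4-bis(benzyloxy)-2-ethenyl-5-methoxybenzene | C=Cc1cc(OCc2ccccc2)c(OC)cc1OCc1ccccc1
A8 | alternative 3 | (±)-2-[2,5-bis(benzyloxy)-4-methoxyphenyl]-5,6,7,8-tetramethoxy-3,4-dihydro-2H-chromene | COc1cc(OCc2ccccc2)c(C2CCc3c(OC)c(OC)c(OC)c(OC)c3O2)cc1OCc1ccccc1
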